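## Retrosynthetic overview

1. The target is released by hydrogenolysis of its octadeca-O-benzyl ether 43; all six inter-ring bonds are diaryl ether C–O bonds.
2. 43 is cut at the E–O–F ether into pentamer phenol 42 and a preformed F–O–G bromide 30 (Chan–Lam ether from phenol 29 and boronic acid 27).
3. 42 is grown one ring at a time (A→B→C→D→E): each ring enters as a bromobenzaldehyde (14, 19, 22, 19) by Cu-catalysed Ullmann etherification, and its CHO is then turned into the next phenol by Baeyer–Villiger/Dakin oxidation.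
4. Ring A (phenol 12) comes from phloroglucinol, the only ring built from acyclic material: an intermolecular Claisen condensation joins diethyl malonate 1 and diethyl 3-oxopentanedioate 2 through a ring C–C bond, followed by Dieckmann closure and decarboxylation.
5. Order: ring A (de novo) → B → C → D → E attached in turn; rings F and G joined to each other separately, then to E; global debenzylation last.

Assumption: the target has no stereocentre or stable stereoaxis, so it is achiral and no stereocontrol is needed; all 18 hydroxyl groups are carried as benzyl ethers.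

## Route

Step 1
Reactants: 1 diethyl malonate; 2 diethyl 3-oxopentanedioate
Product: 4 diethyl 2,4,6-trihydroxybenzene-1,3-dicarboxylate, via triethyl dioxopentanetricarboxylate 3 (not isolated)
Conditions: NaOEt (2 equiv), 1 in excess as medium, 2 added slowly, 100 → 140 °C, EtOH distilled off; then aq. HCl
Reagents that add atoms: none
Why: Intermolecular Claisen condensation in which the sodium enolate of keto diester 2 is C-acylated by an ester group of malonate 1 to give 3 (the key ring C–C bond), after which Dieckmann closure and enolisation to the aromatic diester pull the equilibria forward.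

Step 2
Reactants: 4 diethyl 2,4,6-trihydroxybenzene-1,3-dicarboxylate
Product: 6 phloroglucinol, via trihydroxybenzenedicarboxylic acid 5 (not isolated)
Conditions: KOH, H2O, reflux, N2; then conc. HCl, 80 °C
Reagents that add atoms: none
Why: Saponification, then twofold decarboxylation of the vinylogous β-keto acid, which loses CO2 readily on acidification and warming.

Step 3
Reactants: 6 phloroglucinol
Product: 7 benzene-1,3,5-triyl triacetate
Conditions: Ac2O, pyridine, rt
Reagents that add atoms: acetic anhydride CC(=O)OC(C)=O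
Why: Simple O-acylation; the triacetate is the substrate that allows clean O-benzylation in the next step.

Step 4
Reactants: 7 benzene-1,3,5-triyl triacetate
Product: 8 1,3,5-tris(benzyloxy)benzene
Conditions: BnCl, NaH, DMF, H2O (3 equiv, added slowly), 0 °C → rt
Reagents that add atoms: benzyl chloride ClCc1ccccc1
Why: One-pot deacetylation/Williamson etherification; phenoxide is released slowly by NaOH formed in situ and trapped by BnCl, which suppresses the C-benzylation that free phloroglucinol suffers.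

Step 5
Reactants: 8 1,3,5-tris(benzyloxy)benzene
Product: 10 2,4,6-tris(benzyloxy)benzaldehyde, via iminium chloride 9 (not isolated)
Conditions: POCl3, DMF, 0 °C → rt; then aq. NaOH
Reagents that add atoms: N,N-dimethylformamide CN(C)C=O; water O
Why: Vilsmeier–Haack formylation of a very electron-rich arene; the three free positions are equivalent and the first formyl group deactivates the ring against a second.

Step 6
Reactants: 10 2,4,6-tris(benzyloxy)benzaldehyde
Product: 12 2,4,6-tris(benzyloxy)phenol, via formate 11 (not isolated)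
Conditions: mCPBA, CH2Cl2, 0 °C → rt; NaHCO3 wash; then K2CO3 (cat.), MeOH/THF, rt
Reagents that add atoms: 3-chloroperoxybenzoic acid OOC(=O)c1cccc(Cl)c1
Why: Baeyer–Villiger (Dakin-type) oxidation; the electron-rich aryl group migrates and mild methanolysis of the formate frees the hindered phenol.

Step 7
Reactants: 13 4-bromo-2,6-difluorobenzaldehyde
Product: 14 4-bromo-2,6-bis(benzyloxy)benzaldehyde
Conditions: BnOH (2.2 equiv), NaH, THF/DMF, 0 °C → rt
Reagents that add atoms: benzyl alcohol OCc1ccccc1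
Why: Twofold SNAr; each fluoride is ortho to the activating formyl group and is displaced far faster than the para bromide, which is kept for later couplings.

Step 8
Reactants: 15 5-bromo-1,2,3-trimethoxybenzene
Product: 17 6-bromo-2,3,4-trimethoxybenzaldehyde, via chloro(methoxy)methyl arene 16 (not isolated)
Conditions: Cl2CHOMe, TiCl4, CH2Cl2, −78 → 0 °C; then H2O
Reagents that add atoms: dichloromethyl methyl ether COC(Cl)Cl; water O
Why: Rieche formylation (Friedel–Crafts type); the two free positions are equivalent, and it is run on the methyl ether because TiCl4 would endanger benzyl ethers.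

Step 9
Reactants: 17 6-bromo-2,3,4-trimethoxybenzaldehyde
Product: 18 6-bromo-2,3,4-trihydroxybenzaldehyde
Conditions: BBr3, CH2Cl2, −78 °C → rt; then H2O
Reagents that add atoms: none
Why: Lewis-acid ether cleavage (bromide attacks the methyl of the boron-complexed ether); aryl bromide and aldehyde survive.

Step 10
Reactants: 18 6-bromo-2,3,4-trihydroxybenzaldehyde
Product: 19 6-bromo-2,3,4-tris(benzyloxy)benzaldehyde
Conditions: BnBr, K2CO3, DMF, 60 °C, N2
Reagents that add atoms: benzyl bromide BrCc1ccccc1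
Why: Williamson etherification of all three phenols; excess reagent and warming overcome the hydrogen-bonded ortho-hydroxyl.

Step 11
Reactants: 20 5-bromo-2-hydroxy-3-methoxybenzaldehyde
Product: 21 5-bromo-2,3-dihydroxybenzaldehyde
Conditions: BBr3, CH2Cl2, −78 °C → rt; then H2O
Reagents that add atoms: none
Why: BBr3 demethylation, helped by chelation to the neighbouring phenol.

Step 12
Reactants: 21 5-bromo-2,3-dihydroxybenzaldehyde
Product: 22 5-bromo-2,3-bis(benzyloxy)benzaldehyde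
Conditions: BnBr, K2CO3, DMF, 60 °C, N2
Reagents that add atoms: benzyl bromide BrCc1ccccc1
Why: Williamson etherification of both phenols.

Step 13
Reactants: 15 5-bromo-1,2,3-trimethoxybenzene
Product: 23 5-bromobenzene-1,2,3-triol
Conditions: BBr3, CH2Cl2, −78 °C → rt; then H2O
Reagents that add atoms: none
Why: BBr3 cleavage of the three methyl ethers.

Step 14
Reactants: 23 5-bromobenzene-1,2,3-triol
Product: 24 5-bromo-1,2,3-tris(benzyloxy)benzene
Conditions: BnBr, K2CO3, DMF, 60 °C, N2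
Reagents that add atoms: benzyl bromide BrCc1ccccc1
Why: Williamson etherification under inert gas to protect the pyrogallol from oxidation.

Step 15
Reactants: 24 5-bromo-1,2,3-tris(benzyloxy)benzene
Product: 27 [3,4,5-tris(benzyloxy)phenyl]boronic acid, via aryllithium 25 (not isolated), via lithium triisopropoxyarylborate 26 (not isolated)
Conditions: n-BuLi, THF, −78 °C; B(OiPr)3, −78 °C → rt; then aq. HCl
Reagents that add atoms: triisopropyl borate CC(C)OB(OC(C)C)OC(C)C; water O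
Why: Bromine–lithium exchange at −78 °C is faster than benzylic deprotonation; borate trapping and hydrolysis give the boronic acid.

Step 16
Reactants: 14 4-bromo-2,6-bis(benzyloxy)benzaldehyde
Product: 29 4-bromo-2,6-bis(benzyloxy)phenol, via formate 28 (not isolated)
Conditions: mCPBA, CH2Cl2, 0 °C → rt; NaHCO3 wash; then K2CO3 (cat.), MeOH/THF, rt
Reagents that add atoms: 3-chloroperoxybenzoic acid OOC(=O)c1cccc(Cl)c1
Why: Baeyer–Villiger/Dakin oxidation; the two ortho benzyloxy groups make the aryl group migrate.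

Step 17
Reactants: 29 4-bromo-2,6-bis(benzyloxy)phenol; 27 [3,4,5-tris(benzyloxy)phenyl]boronic acid (2 equiv)
Product: 30 5-bromo-1,3-bis(benzyloxy)-2-[3,4,5-tris(benzyloxy)phenoxy]benzene
Conditions: Cu(OAc)2 (1 equiv, turned over by air), pyridine, 4 Å MS, CH2Cl2, air, rt
Reagents that add atoms: none
Why: Chan–Lam–Evans oxidative C–O coupling runs at room temperature, tolerates di-ortho-substituted phenols and leaves the aryl bromide untouched.

Step 18
Reactants: 12 2,4,6-tris(benzyloxy)phenol; 14 4-bromo-2,6-bis(benzyloxy)benzaldehyde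
Product: 31 dimer aldehyde 2,6-bis(benzyloxy)-4-[2,4,6-tris(benzyloxy)phenoxy]benzaldehyde
Conditions: CuI (10 mol %), picolinic acid (20 mol %), K3PO4, DMSO, 90 °C, Ar
Reagents that add atoms: none
Why: Ullmann-type Cu(I)/picolinic acid etherification; a hindered phenoxide meets an unhindered bromide activated by the para formyl group.

Step 19
Reactants: 31 dimer aldehyde
Product: 33 dimer phenol 2,6-bis(benzyloxy)-4-[2,4,6-tris(benzyloxy)phenoxy]phenol, via dimer formate 32 (not isolated)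
Conditions: mCPBA (1.2 equiv), CH2Cl2, 0 °C; NaHCO3 wash; then K2CO3 (cat.), MeOH/THF, rt
Reagents that add atoms: 3-chloroperoxybenzoic acid OOC(=O)c1cccc(Cl)c1
Why: Baeyer–Villiger/Dakin oxidation; the aldehyde carbon (two ortho OBn, para OAr) is lost as formate and becomes the ring-B phenol.

Step 20
Reactants: 33 dimer phenol; 19 6-bromo-2,3,4-tris(benzyloxy)benzaldehyde
Product: 34 trimer aldehyde (2,3,4-tris(benzyloxy)-6-aryloxybenzaldehyde; aryloxy = phenoxide of 33)
Conditions: CuI (20 mol %), picolinic acid (40 mol %), K3PO4, DMSO, 100 °C, Ar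
Reagents that add atoms: none
Why: Ullmann etherification; the ortho formyl group activates the C–Br bond and offsets the steric load of the tri-ortho-substituted ether.

Step 21
Reactants: 34 trimer aldehyde
Product: 36 trimer phenol (2,3,4-tris(benzyloxy)-6-aryloxyphenol; aryloxy = phenoxide of 33), via trimer formate 35 (not isolated)
Conditions: mCPBA (1.2 equiv), CH2Cl2, 0 °C; NaHCO3 wash; then K2CO3 (cat.), MeOH/THF, rt
Reagents that add atoms: 3-chloroperoxybenzoic acid OOC(=O)c1cccc(Cl)c1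
Why: Baeyer–Villiger/Dakin oxidation of an aldehyde flanked by OAr and OBn; it is faster than attack of the peracid on the electron-rich rings at 0 °C.

Step 22
Reactants: 36 trimer phenol; 22 5-bromo-2,3-bis(benzyloxy)benzaldehyde
Product: 37 tetramer aldehyde (2,3-bis(benzyloxy)-5-aryloxybenzaldehyde; aryloxy = phenoxide of 36)
Conditions: CuI (10 mol %), picolinic acid (20 mol %), K3PO4, DMSO, 90 °C, Ar
Reagents that add atoms: none
Why: Ullmann etherification of a hindered phenoxide with a bromide that has no ortho substituent.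

Step 23
Reactants: 37 tetramer aldehyde
Product: 39 tetramer phenol (2,3-bis(benzyloxy)-5-aryloxyphenol; aryloxy = phenoxide of 36), via tetramer formate 38 (not isolated)
Conditions: mCPBA (1.2 equiv), CH2Cl2, 0 °C → rt; NaHCO3 wash; then K2CO3 (cat.), MeOH/THF, rt
Reagents that add atoms: 3-chloroperoxybenzoic acid OOC(=O)c1cccc(Cl)c1
Why: Baeyer–Villiger/Dakin oxidation; the ortho benzyloxy group makes aryl migrate in preference to hydride.

Step 24
Reactants: 39 tetramer phenol; 19 6-bromo-2,3,4-tris(benzyloxy)benzaldehyde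
Product: 40 pentamer aldehyde (2,3,4-tris(benzyloxy)-6-aryloxybenzaldehyde; aryloxy = phenoxide of 39)
Conditions: CuI (10 mol %), picolinic acid (20 mol %), K3PO4, DMSO, 90 °C, Ar
Reagents that add atoms: none
Why: Ullmann etherification of a mono-ortho-substituted phenoxide with the ortho-formyl-activated bromide.

Step 25
Reactants: 40 pentamer aldehyde
Product: 42 pentamer phenol (2,3,4-tris(benzyloxy)-6-aryloxyphenol; aryloxy = phenoxide of 39), via pentamer formate 41 (not isolated)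
Conditions: mCPBA (1.2 equiv), CH2Cl2, 0 °C; NaHCO3 wash; then K2CO3 (cat.), MeOH/THF, rt
Reagents that add atoms: 3-chloroperoxybenzoic acid OOC(=O)c1cccc(Cl)c1
Why: Baeyer–Villiger/Dakin oxidation, as in step 21.

Step 26
Reactants: 42 pentamer phenol; 30 5-bromo-1,3-bis(benzyloxy)-2-[3,4,5-tris(benzyloxy)phenoxy]benzene (1.5 equiv)
Product: 43 octadeca-O-benzyl ether of the target (42 O-arylated at the bromine-bearing carbon of 30)
Conditions: CuI (20 mol %), picolinic acid (40 mol %), K3PO4, DMSO, 100 °C, Ar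
Reagents that add atoms: none
Why: Convergent Ullmann etherification; the bromide of 30 has no ortho substituent, so only the phenol side is hindered.

Step 27
Reactants: 43 octadeca-O-benzyl ether
Product: 44 CNP0130704.0 (target)
Conditions: H2 (1 atm), 10 % Pd/C, THF/MeOH, rt; filtered and concentrated under Ar
Reagents that add atoms: none
Why: Heterogeneous hydrogenolysis cleaves all 18 benzyl ethers while the diaryl ethers are inert.

## Compound list

1 | diethyl malonate | CCOC(=O)CC(=O)OCC | starting material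
2 | diethyl 3-oxopentanedioate (diethyl acetonedicarboxylate) | CCOC(=O)CC(=O)CC(=O)OCC | starting material
3 | triethyl 2,4-dioxopentane-1,3,5-tricarboxylate | CCOC(=O)CC(=O)C(C(=O)OCC)C(=O)CC(=O)OCC | intermediate (not isolated)
4 | diethyl 2,4,6-trihydroxybenzene-1,3-dicarboxylate | CCOC(=O)c1c(O)cc(O)c(C(=O)OCC)c1O | intermediate
5 | 2,4,6-trihydroxybenzene-1,3-dicarboxylic acid | OC(=O)c1c(O)cc(O)c(C(=O)O)c1O | intermediate (not isolated)
6 | phloroglucinol (benzene-1,3,5-triol) | Oc1cc(O)cc(O)c1 | intermediate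
7 | benzene-1,3,5-triyl triacetate | CC(=O)Oc1cc(OC(C)=O)cc(OC(C)=O)c1 | intermediate
8 | 1,3,5-tris(benzyloxy)benzene | c1c(OCc9ccccc9)cc(OCc9ccccc9)cc1OCc9ccccc9 | intermediate
9 | N-[2,4,6-tris(benzyloxy)benzylidene]-N-methylmethanaminium chloride | C[N+](C)=Cc1c(OCc9ccccc9)cc(OCc9ccccc9)cc1OCc9ccccc9.[Cl-] | intermediate (not isolated)
10 | 2,4,6-tris(benzyloxy)benzaldehyde | O=Cc1c(OCc9ccccc9)cc(OCc9ccccc9)cc1OCc9ccccc9 | intermediate
11 | 2,4,6-tris(benzyloxy)phenyl formate | O=COc1c(OCc9ccccc9)cc(OCc9ccccc9)cc1OCc9ccccc9 | intermediate (not isolated)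
12 | 2,4,6-tris(benzyloxy)phenol | Oc1c(OCc9ccccc9)cc(OCc9ccccc9)cc1OCc9ccccc9 | intermediate
13 | 4-bromo-2,6-difluorobenzaldehyde | O=Cc1c(F)cc(Br)cc1F | starting material
14 | 4-bromo-2,6-bis(benzyloxy)benzaldehyde | O=Cc1c(OCc9ccccc9)cc(Br)cc1OCc9ccccc9 | intermediate
15 | 5-bromo-1,2,3-trimethoxybenzene | COc1cc(Br)cc(OC)c1OC | starting material
16 | 1-bromo-2-[chloro(methoxy)methyl]-3,4,5-trimethoxybenzene | COC(Cl)c1c(Br)cc(OC)c(OC)c1OC | intermediate (not isolated)
17 | 6-bromo-2,3,4-trimethoxybenzaldehyde | COc1cc(Br)c(C=O)c(OC)c1OC | intermediate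
18 | 6-bromo-2,3,4-trihydroxybenzaldehyde | O=Cc1c(Br)cc(O)c(O)c1O | intermediate
19 | 6-bromo-2,3,4-tris(benzyloxy)benzaldehyde | O=Cc1c(Br)cc(OCc9ccccc9)c(OCc9ccccc9)c1OCc9ccccc9 | intermediate
20 | 5-bromo-2-hydroxy-3-methoxybenzaldehyde | COc1cc(Br)cc(C=O)c1O | starting material
21 | 5-bromo-2,3-dihydroxybenzaldehyde | O=Cc1cc(Br)cc(O)c1O | intermediate
22 | 5-bromo-2,3-bis(benzyloxy)benzaldehyde | O=Cc1cc(Br)cc(OCc9ccccc9)c1OCc9ccccc9 | intermediate
23 | 5-bromobenzene-1,2,3-triol | Oc1cc(Br)cc(O)c1O | intermediate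
24 | 5-bromo-1,2,3-tris(benzyloxy)benzene | Brc1cc(OCc9ccccc9)c(OCc9ccccc9)c(OCc9ccccc9)c1 | intermediate
25 | [3,4,5-tris(benzyloxy)phenyl]lithium | [Li]c1cc(OCc9ccccc9)c(OCc9ccccc9)c(OCc9ccccc9)c1 | intermediate (not isolated)
26 | lithium triisopropoxy[3,4,5-tris(benzyloxy)phenyl]borate | [Li+].CC(C)O[B-](OC(C)C)(OC(C)C)c1cc(OCc9ccccc9)c(OCc9ccccc9)c(OCc9ccccc9)c1 | intermediate (not isolated)
27 | [3,4,5-tris(benzyloxy)phenyl]boronic acid | OB(O)c1cc(OCc9ccccc9)c(OCc9ccccc9)c(OCc9ccccc9)c1 | intermediate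
28 | 4-bromo-2,6-bis(benzyloxy)phenyl formate | O=COc1c(OCc9ccccc9)cc(Br)cc1OCc9ccccc9 | intermediate (not isolated)
29 | 4-bromo-2,6-bis(benzyloxy)phenol | Oc1c(OCc9ccccc9)cc(Br)cc1OCc9ccccc9 | intermediate
30 | 5-bromo-1,3-bis(benzyloxy)-2-[3,4,5-tris(benzyloxy)phenoxy]benzene (F–O–G bromide) | Brc1cc(OCc9ccccc9)c(Oc2cc(OCc9ccccc9)c(OCc9ccccc9)c(OCc9ccccc9)c2)c(OCc9ccccc9)c1 | intermediate
31 | dimer aldehyde: 2,6-bis(benzyloxy)-4-[2,4,6-tris(benzyloxy)phenoxy]benzaldehyde | c9ccccc9COc1cc(OCc9ccccc9)c(Oc2cc(OCc9ccccc9)c(C=O)c(OCc9ccccc9)c2)c(OCc9ccccc9)c1 | intermediate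
32 | dimer formate: 2,6-bis(benzyloxy)-4-[2,4,6-tris(benzyloxy)phenoxy]phenyl formate | c9ccccc9COc1cc(OCc9ccccc9)c(Oc2cc(OCc9ccccc9)c(OC=O)c(OCc9ccccc9)c2)c(OCc9ccccc9)c1 | intermediate (not isolated)
33 | dimer phenol: 2,6-bis(benzyloxy)-4-[2,4,6-tris(benzyloxy)phenoxy]phenol | c9ccccc9COc1cc(OCc9ccccc9)c(Oc2cc(OCc9ccccc9)c(O)c(OCc9ccccc9)c2)c(OCc9ccccc9)c1 | intermediate
34 | trimer aldehyde: 2,3,4-tris(benzyloxy)-6-(aryloxy)benzaldehyde, aryloxy = phenoxide of 33 | c9ccccc9COc1cc(OCc9ccccc9)c(Oc2cc(OCc9ccccc9)c(Oc3cc(OCc9ccccc9)c(OCc9ccccc9)c(OCc9ccccc9)c3C=O)c(OCc9ccccc9)c2)c(OCc9ccccc9)c1 | intermediate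
35 | trimer formate: formate ester of 36 | c9ccccc9COc1cc(OCc9ccccc9)c(Oc2cc(OCc9ccccc9)c(Oc3cc(OCc9ccccc9)c(OCc9ccccc9)c(OCc9ccccc9)c3OC=O)c(OCc9ccccc9)c2)c(OCc9ccccc9)c1 | intermediate (not isolated)
36 | trimer phenol: 2,3,4-tris(benzyloxy)-6-(aryloxy)phenol, aryloxy = phenoxide of 33 | c9ccccc9COc1cc(OCc9ccccc9)c(Oc2cc(OCc9ccccc9)c(Oc3cc(OCc9ccccc9)c(OCc9ccccc9)c(OCc9ccccc9)c3O)c(OCc9ccccc9)c2)c(OCc9ccccc9)c1 | intermediate
37 | tetramer aldehyde: 2,3-bis(benzyloxy)-5-(aryloxy)benzaldehyde, aryloxy = phenoxide of 36 | c9ccccc9COc1cc(OCc9ccccc9)c(Oc2cc(OCc9ccccc9)c(Oc3cc(OCc9ccccc9)c(OCc9ccccc9)c(OCc9ccccc9)c3Oc4cc(OCc9ccccc9)c(OCc9ccccc9)c(C=O)c4)c(OCc9ccccc9)c2)c(OCc9ccccc9)c1 | intermediate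
38 | tetramer formate: formate ester of 39 | c9ccccc9COc1cc(OCc9ccccc9)c(Oc2cc(OCc9ccccc9)c(Oc3cc(OCc9ccccc9)c(OCc9ccccc9)c(OCc9ccccc9)c3Oc4cc(OCc9ccccc9)c(OCc9ccccc9)c(OC=O)c4)c(OCc9ccccc9)c2)c(OCc9ccccc9)c1 | intermediate (not isolated)
39 | tetramer phenol: 2,3-bis(benzyloxy)-5-(aryloxy)phenol, aryloxy = phenoxide of 36 | c9ccccc9COc1cc(OCc9ccccc9)c(Oc2cc(OCc9ccccc9)c(Oc3cc(OCc9ccccc9)c(OCc9ccccc9)c(OCc9ccccc9)c3Oc4cc(OCc9ccccc9)c(OCc9ccccc9)c(O)c4)c(OCc9ccccc9)c2)c(OCc9ccccc9)c1 | intermediate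
40 | pentamer aldehyde: 2,3,4-tris(benzyloxy)-6-(aryloxy)benzaldehyde, aryloxy = phenoxide of 39 | c9ccccc9COc1cc(OCc9ccccc9)c(Oc2cc(OCc9ccccc9)c(Oc3cc(OCc9ccccc9)c(OCc9ccccc9)c(OCc9ccccc9)c3Oc4cc(OCc9ccccc9)c(OCc9ccccc9)c(Oc5cc(OCc9ccccc9)c(OCc9ccccc9)c(OCc9ccccc9)c5C=O)c4)c(OCc9ccccc9)c2)c(OCc9ccccc9)c1 | intermediate
41 | pentamer formate: formate ester of 42 | c9ccccc9COc1cc(OCc9ccccc9)c(Oc2cc(OCc9ccccc9)c(Oc3cc(OCc9ccccc9)c(OCc9ccccc9)c(OCc9ccccc9)c3Oc4cc(OCc9ccccc9)c(OCc9ccccc9)c(Oc5cc(OCc9ccccc9)c(OCc9ccccc9)c(OCc9ccccc9)c5OC=O)c4)c(OCc9ccccc9)c2)c(OCc9ccccc9)c1 | intermediate (not isolated)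
42 | pentamer phenol: 2,3,4-tris(benzyloxy)-6-(aryloxy)phenol, aryloxy = phenoxide of 39 | c9ccccc9COc1cc(OCc9ccccc9)c(Oc2cc(OCc9ccccc9)c(Oc3cc(OCc9ccccc9)c(OCc9ccccc9)c(OCc9ccccc9)c3Oc4cc(OCc9ccccc9)c(OCc9ccccc9)c(Oc5cc(OCc9ccccc9)c(OCc9ccccc9)c(OCc9ccccc9)c5O)c4)c(OCc9ccccc9)c2)c(OCc9ccccc9)c1 | intermediate
43 | octadeca-O-benzyl ether of the target (all 18 OH as OBn) | c9ccccc9COc1cc(OCc9ccccc9)c(Oc2cc(OCc9ccccc9)c(Oc3cc(OCc9ccccc9)c(OCc9ccccc9)c(OCc9ccccc9)c3Oc4cc(OCc9ccccc9)c(OCc9ccccc9)c(Oc5cc(OCc9ccccc9)c(OCc9ccccc9)c(OCc9ccccc9)c5Oc6cc(OCc9ccccc9)c(Oc7cc(OCc9ccccc9)c(OCc9ccccc9)c(OCc9ccccc9)c7)c(OCc9ccccc9)c6)c4)c(OCc9ccccc9)c2)c(OCc9ccccc9)c1 | intermediate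
44 | CNP0130704.0, heptameric fuhalol-type phlorotannin (free octadecaol, achiral) | Oc1cc(O)c(Oc2cc(O)c(Oc3cc(O)c(O)c(O)c3Oc3cc(O)c(O)c(Oc4cc(O)c(O)c(O)c4Oc4cc(O)c(Oc5cc(O)c(O)c(O)c5)c(O)c4)c3)c(O)c2)c(O)c1 | target

## Summary

Total step count: 27.
Longest linear sequence: 16 steps (steps 1–6, then 18–27).

Three steps most likely to fail:

Step 20. The ether between phenol 33 (two ortho OBn) and bromide 19 (ortho CHO) has three ortho substituents and may couple slowly or not at all. The fallback forms this hindered ether before the ortho carbon is in place and adds ring A last. It sets out from 30, which already holds the 2,6-bis(benzyloxy)phenyl 3,4,5-tris(benzyloxy)phenyl ether with a bromide on the future ring B. Vilsmeier–Haack formylation (POCl3, DMF, 60 °C; then aq. NaOH) attacks the tetra-oxygenated ring, whose two free positions are equivalent and more activated than those of the bromo ring. It gives, through the iminium chloride F1, 6-[4-bromo-2,6-bis(benzyloxy)phenoxy]-2,3,4-tris(benzyloxy)benzaldehyde F2. Ullmann coupling of phenol 12 with the unhindered bromide of F2 (CuI, picolinic acid, K3PO4, DMSO, 90 °C) then gives 34, where the main route is rejoined.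

Step 26. The union of the large hindered phenol 42 with the dimer bromide 30 may be sluggish. The fallback sets out from 42 and grows the chain stepwise instead. Coupling with the small, formyl-activated bromide 14 under the same copper conditions gives the hexamer aldehyde F3. Baeyer–Villiger oxidation with mCPBA gives the hexamer formate F4, and methanolysis gives the hexamer phenol F5. Ring G is then attached at room temperature by Chan–Lam–Evans coupling with boronic acid 27 (Cu(OAc)2, pyridine, 4 Å MS, CH2Cl2, air), which gives 43.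

Step 17. The Chan–Lam coupling of the di-ortho-substituted phenol 29 may give low conversion. The fallback sets out from 24 and uses halide selectivity instead of a boronic acid. Aromatic Finkelstein exchange (CuI, NaI, trans-N,N'-dimethylcyclohexane-1,2-diamine, dioxane, 110 °C) gives 5-iodo-1,2,3-tris(benzyloxy)benzene F6. Ullmann coupling of phenol 29 with F6 at 70–80 °C (CuI, picolinic acid, K3PO4, DMSO), where the C–I bond reacts well before the C–Br bond of 29, gives 30.

## Further compounds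

F1 | step 20 | N-{6-[4-bromo-2,6-bis(benzyloxy)phenoxy]-2,3,4-tris(benzyloxy)benzylidene}-N-methylmethanaminium chloride | C[N+](C)=Cc3c(Oc2c(OCc9ccccc9)cc(Br)cc2OCc9ccccc9)cc(OCc9ccccc9)c(OCc9ccccc9)c3OCc9ccccc9.[Cl-]
F2 | step 20 | 6-[4-bromo-2,6-bis(benzyloxy)phenoxy]-2,3,4-tris(benzyloxy)benzaldehyde | O=Cc3c(Oc2c(OCc9ccccc9)cc(Br)cc2OCc9ccccc9)cc(OCc9ccccc9)c(OCc9ccccc9)c3OCc9ccccc9
F3 | step 26 | hexamer aldehyde: 2,6-bis(benzyloxy)-4-(aryloxy)benzaldehyde, aryloxy = phenoxide of 42 | c9ccccc9COc1cc(OCc9ccccc9)c(Oc2cc(OCc9ccccc9)c(Oc3cc(OCc9ccccc9)c(OCc9ccccc9)c(OCc9ccccc9)c3Oc4cc(OCc9ccccc9)c(OCc9ccccc9)c(Oc5cc(OCc9ccccc9)c(OCc9ccccc9)c(OCc9ccccc9)c5Oc6cc(OCc9ccccc9)c(C=O)c(OCc9ccccc9)c6)c4)c(OCc9ccccc9)c2)c(OCc9ccccc9)c1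
F4 | step 26 | hexamer formate: formate ester of F5 | c9ccccc9COc1cc(OCc9ccccc9)c(Oc2cc(OCc9ccccc9)c(Oc3cc(OCc9ccccc9)c(OCc9ccccc9)c(OCc9ccccc9)c3Oc4cc(OCc9ccccc9)c(OCc9ccccc9)c(Oc5cc(OCc9ccccc9)c(OCc9ccccc9)c(OCc9ccccc9)c5Oc6cc(OCc9ccccc9)c(OC=O)c(OCc9ccccc9)c6)c4)c(OCc9ccccc9)c2)c(OCc9ccccc9)c1
F5 | step 26 | hexamer phenol: 2,6-bis(benzyloxy)-4-(aryloxy)phenol, aryloxy = phenoxide of 42 | c9ccccc9COc1cc(OCc9ccccc9)c(Oc2cc(OCc9ccccc9)c(Oc3cc(OCc9ccccc9)c(OCc9ccccc9)c(OCc9ccccc9)c3Oc4cc(OCc9ccccc9)c(OCc9ccccc9)c(Oc5cc(OCc9ccccc9)c(OCc9ccccc9)c(OCc9ccccc9)c5Oc6cc(OCc9ccccc9)c(O)c(OCc9ccccc9)c6)c4)c(OCc9ccccc9)c2)c(OCc9ccccc9)c1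
F6 | step 17 | 5-iodo-1,2,3-tris(benzyloxy)benzene | Ic1cc(OCc9ccccc9)c(OCc9ccccc9)c(OCc9ccccc9)c1
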